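**Plan**

Oxolane numbering: O1, C2 (3,4-dimethoxyphenyl), C3 and C4 (methyls), C5 (4-hydroxy-3,5-dimethoxyphenyl). C5 is the benzylic carbon para to the only free phenolic OH, which is flanked by two OMe groups; a flavin-dependent 4-alkylphenol oxidase turns exactly this position into a p-quinone methide carbon.
Retrosynthesis: cut O1–C5 (seco alcohol 15), take the C4 methyl back to a C4=CH2 alkene and then a C4 ketone, cut C4–C5 (Weinreb amide plus benzylic Grignard reagent), and finally cut C2–C3 (aldol).
Forward: C2–C3 is joined first, then C4–C5, C4 gains its methyl carbon by methylenation, and the only ring closes in the last step.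
Stereochemistry: C2 and C3 come from an oxazolidinone-controlled syn-aldol; C4 from hydroxyl-directed hydrogenation of the 1,1-disubstituted alkene; C5 is set in the ring closure, trans to the C4 methyl.

Key step: step 11

Remark: the oxidase is taken to be eugenol oxidase (FAD-dependent, Rhodococcus jostii type) or a variant with an enlarged binding pocket; acceptance of a substrate of this size is an assumption.

**Route**

Step 1
Reactants: 1 syringaldehyde (4-hydroxy-3,5-dimethoxybenzaldehyde)
Product: 2 3,5-dimethoxy-4-[(triisopropylsilyl)oxy]benzaldehyde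
Conditions: iPr3SiCl, imidazole, DMF, rt
Reagents that add atoms: chlorotriisopropylsilane, CC(C)[Si](Cl)(C(C)C)C(C)C
Why: Imidazole-promoted silyl ether formation masks the acidic phenol, which would quench the Grignard reagent of step 7, as a fluoride-labile ether that tolerates hydride, Grignard and titanium reagents.

Step 2
Reactants: 2 3,5-dimethoxy-4-[(triisopropylsilyl)oxy]benzaldehyde
Product: 3 {3,5-dimethoxy-4-[(triisopropylsilyl)oxy]phenyl}methanol
Conditions: NaBH4, MeOH, 0 °C
Reagents that add atoms: none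
Why: Borohydride reduction of the aryl aldehyde to the benzylic alcohol is chemoselective and leaves the aryl silyl ether intact.

Step 3
Reactants: 3 {3,5-dimethoxy-4-[(triisopropylsilyl)oxy]phenyl}methanol
Product: 4 {[4-(chloromethyl)-2,6-dimethoxyphenyl]oxy}triisopropylsilane
Conditions: SOCl2, pyridine, CH2Cl2, 0 °C
Reagents that add atoms: thionyl chloride, O=S(Cl)Cl
Why: Deoxychlorination with thionyl chloride is facile for this electron-rich benzylic alcohol, and pyridine takes up the HCl so that the silyl ether survives.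

Step 4
Reactants: 5 (R)-4-benzyl-3-propionyloxazolidin-2-one; 6 veratraldehyde (3,4-dimethoxybenzaldehyde)
Product: 8 (R)-4-benzyl-3-[(2R,3R)-3-(3,4-dimethoxyphenyl)-3-hydroxy-2-methylpropanoyl]oxazolidin-2-one, via dibutylboron Z-enolate 7 (not isolated)
Conditions: Bu2BOTf, iPr2NEt, CH2Cl2, 0 °C; then 6, −78 → 0 °C; then NaH2PO4/Na2HPO4 buffer pH 7, MeOH, H2O2, 0 °C
Reagents that add atoms: none
Why: Evans syn-aldol reaction, in which the Z-boron enolate reacts through a closed Zimmerman–Traxler chair on the enolate face away from the benzyl group of the auxiliary, sets the (2R,3R) syn pair that becomes C3 and C2 of the oxolane.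

Step 5
Reactants: 8 (R)-4-benzyl-3-[(2R,3R)-3-(3,4-dimethoxyphenyl)-3-hydroxy-2-methylpropanoyl]oxazolidin-2-one
Product: 9 (2R,3R)-3-(3,4-dimethoxyphenyl)-3-hydroxy-N-methoxy-N,2-dimethylpropanamide
Conditions: MeNH(OMe)·HCl, AlMe3, CH2Cl2, −15 → 0 °C; aq. potassium sodium tartrate
Reagents that add atoms: N,O-dimethylhydroxylamine hydrochloride, CNOC.Cl
Why: Weinreb transamidation with the aluminium amide is assisted by the free β-hydroxyl, attacks the exocyclic carbonyl and releases the auxiliary without epimerising the α-centre.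

Step 6
Reactants: 9 (2R,3R)-3-(3,4-dimethoxyphenyl)-3-hydroxy-N-methoxy-N,2-dimethylpropanamide
Product: 10 (2R,3R)-3-[(tert-butyldimethylsilyl)oxy]-3-(3,4-dimethoxyphenyl)-N-methoxy-N,2-dimethylpropanamide
Conditions: tBuMe2SiOTf, 2,6-lutidine, CH2Cl2, 0 °C
Reagents that add atoms: tert-butyldimethylsilyl trifluoromethanesulfonate, CC(C)(C)[Si](C)(C)OS(=O)(=O)C(F)(F)F
Why: Silylation with the silyl triflate protects the benzylic hydroxyl so that it does not consume the Grignard reagent and so that retro-aldol cleavage of the later β-oxy ketone is blocked.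

Step 7
Reactants: 4 {[4-(chloromethyl)-2,6-dimethoxyphenyl]oxy}triisopropylsilane; 10 (2R,3R)-3-[(tert-butyldimethylsilyl)oxy]-3-(3,4-dimethoxyphenyl)-N-methoxy-N,2-dimethylpropanamide
Product: 12 (3R,4R)-4-[(tert-butyldimethylsilyl)oxy]-4-(3,4-dimethoxyphenyl)-1-{3,5-dimethoxy-4-[(triisopropylsilyl)oxy]phenyl}-3-methylbutan-2-one, via benzylic Grignard reagent 11 (not isolated)
Conditions: 4, Mg turnings (excess), Et2O, 0 °C, slow addition; then 10, THF, −10 → 0 °C; aq. NH4Cl
Reagents that add atoms: none
Why: Weinreb ketone synthesis, in which the benzylic Grignard reagent adds once to give a stable magnesium chelate that collapses to the ketone only on work-up, forms the C4–C5 bond without over-addition and without exposing the α-stereocentre to base as a ketone.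

Step 8
Reactants: 12 (3R,4R)-4-[(tert-butyldimethylsilyl)oxy]-4-(3,4-dimethoxyphenyl)-1-{3,5-dimethoxy-4-[(triisopropylsilyl)oxy]phenyl}-3-methylbutan-2-one
Product: 13 tert-butyl{[(1R,2S)-1-(3,4-dimethoxyphenyl)-3-({3,5-dimethoxy-4-[(triisopropylsilyl)oxy]phenyl}methyl)-2-methylbut-3-en-1-yl]oxy}dimethylsilane
Conditions: Zn, CH2Br2, TiCl4, THF, 0 °C (aged reagent); then 12, CH2Cl2, 0 °C → rt
Reagents that add atoms: dibromomethane, BrCBr
Why: Takai–Lombardo methylenation uses a nonbasic zinc–titanium methylene reagent that converts enolisable, epimerisable ketones into 1,1-disubstituted alkenes, so the α-stereocentre and the acidic benzylic CH2 should be preserved.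

Step 9
Reactants: 13 tert-butyl{[(1R,2S)-1-(3,4-dimethoxyphenyl)-3-({3,5-dimethoxy-4-[(triisopropylsilyl)oxy]phenyl}methyl)-2-methylbut-3-en-1-yl]oxy}dimethylsilane
Product: 14 4-[(3S,4R)-4-(3,4-dimethoxyphenyl)-4-hydroxy-3-methyl-2-methylidenebutyl]-2,6-dimethoxyphenol
Conditions: Bu4NF, THF, 0 °C → rt; aq. NH4Cl
Reagents that add atoms: none
Why: Fluoride-mediated desilylation, driven by the strong Si–F bond, removes the aryl and the secondary silyl ether in one operation and frees both the directing hydroxyl and the phenol.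

Step 10
Reactants: 14 4-[(3S,4R)-4-(3,4-dimethoxyphenyl)-4-hydroxy-3-methyl-2-methylidenebutyl]-2,6-dimethoxyphenol
Product: 15 4-[(2R,3S,4R)-4-(3,4-dimethoxyphenyl)-4-hydroxy-2,3-dimethylbutyl]-2,6-dimethoxyphenol
Conditions: [Rh(nbd)(dppb)]BF4 (5 mol %; nbd = norbornadiene, dppb = Ph2P(CH2)4PPh2), H2 (60 bar), CH2Cl2, rt
Reagents that add atoms: none
Why: In this hydroxyl-directed homogeneous hydrogenation the cationic rhodium catalyst chelates the homoallylic hydroxyl and the alkene, the allylic methyl turns toward the =CH2 terminus to avoid allylic 1,2-strain with the arylmethyl group, and the aryl group on the carbinol sits pseudo-equatorial, so both hydrogens should arrive on the hydroxyl-bearing face and set the future C4 centre with its methyl syn to the existing methyl.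

Step 11
Reactants: 15 4-[(2R,3S,4R)-4-(3,4-dimethoxyphenyl)-4-hydroxy-2,3-dimethylbutyl]-2,6-dimethoxyphenol
Product: 17 (2R,3S,4S,5S)-2-(3,4-dimethoxyphenyl)-5-(4-hydroxy-3,5-dimethoxyphenyl)-3,4-dimethyloxolane, via p-quinone methide 16 (not isolated)
Conditions: eugenol oxidase (FAD-dependent 4-alkylphenol oxidase), air (O2), catalase, KH2PO4/K2HPO4 buffer pH 7.5, 10 vol% DMSO, 25 °C
Reagents that add atoms: none
Why: Proposed new method: the flavin of the oxidase should abstract a hydride from the benzylic CH2 (future C5) para to the bound phenolate of 15 to give the p-quinone methide 16, while O2 reoxidises the reduced flavin to give H2O2 that catalase removes. The hydroxyl on the future C2 then adds to the methide carbon in a 5-exo-trig oxa-conjugate addition that forms O1–C5, closes the oxolane and restores the aromatic ring. The closest known reaction type is the oxidation of 4-alkylphenols by vanillyl alcohol oxidase and eugenol oxidase through enzyme-bound p-quinone methides that are trapped by water, with Ag2O- or DDQ-mediated quinone methide etherification as the chemical counterpart. The new C5 centre is controlled by the C4 stereocentre, because with C4–H eclipsing the methide (minimal allylic 1,3-strain) the tethered oxygen reaches the face that leaves the aryl group trans to the C4 methyl, which is also the more stable arrangement of the ring. The step needs chemoselectivity between two electron-rich benzylic positions, and the substrate secures it because only the 4-hydroxy-3,5-dimethoxyphenyl ring has the free para-hydroxyl that these oxidases require, so the benzylic carbinol of the dimethoxyphenyl ring is not oxidised. Intramolecular capture through a five-membered transition state should outrun both addition of water and tautomerisation of 16 to the styrene.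

**Compound list**

1 | syringaldehyde (4-hydroxy-3,5-dimethoxybenzaldehyde) | COc1cc(C=O)cc(OC)c1O | starting material
2 | 3,5-dimethoxy-4-[(triisopropylsilyl)oxy]benzaldehyde | COc1cc(C=O)cc(OC)c1O[Si](C(C)C)(C(C)C)C(C)C | intermediate
3 | {3,5-dimethoxy-4-[(triisopropylsilyl)oxy]phenyl}methanol | COc1cc(CO)cc(OC)c1O[Si](C(C)C)(C(C)C)C(C)C | intermediate
4 | {[4-(chloromethyl)-2,6-dimethoxyphenyl]oxy}triisopropylsilane | COc1cc(CCl)cc(OC)c1O[Si](C(C)C)(C(C)C)C(C)C | intermediate
5 | (R)-4-benzyl-3-propionyloxazolidin-2-one | CCC(=O)N1[C@H](Cc2ccccc2)COC1=O | starting material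
6 | veratraldehyde (3,4-dimethoxybenzaldehyde) | COc1ccc(C=O)cc1OC | starting material
7 | (R,Z)-4-benzyl-3-{1-[(dibutylboranyl)oxy]prop-1-en-1-yl}oxazolidin-2-one (boron enolate, not isolated) | C/C=C(\OB(CCCC)CCCC)N1[C@H](Cc2ccccc2)COC1=O | intermediate
8 | (R)-4-benzyl-3-[(2R,3R)-3-(3,4-dimethoxyphenyl)-3-hydroxy-2-methylpropanoyl]oxazolidin-2-one | COc1ccc([C@H](O)[C@@H](C)C(=O)N2[C@H](Cc3ccccc3)COC2=O)cc1OC | intermediate
9 | (2R,3R)-3-(3,4-dimethoxyphenyl)-3-hydroxy-N-methoxy-N,2-dimethylpropanamide | COc1ccc([C@H](O)[C@@H](C)C(=O)N(C)OC)cc1OC | intermediate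
10 | (2R,3R)-3-[(tert-butyldimethylsilyl)oxy]-3-(3,4-dimethoxyphenyl)-N-methoxy-N,2-dimethylpropanamide | COc1ccc([C@H](O[Si](C)(C)C(C)(C)C)[C@@H](C)C(=O)N(C)OC)cc1OC | intermediate
11 | {3,5-dimethoxy-4-[(triisopropylsilyl)oxy]benzyl}magnesium chloride (not isolated) | COc1cc(C[Mg]Cl)cc(OC)c1O[Si](C(C)C)(C(C)C)C(C)C | intermediate
12 | (3R,4R)-4-[(tert-butyldimethylsilyl)oxy]-4-(3,4-dimethoxyphenyl)-1-{3,5-dimethoxy-4-[(triisopropylsilyl)oxy]phenyl}-3-methylbutan-2-one | COc1ccc([C@H](O[Si](C)(C)C(C)(C)C)[C@@H](C)C(=O)Cc2cc(OC)c(O[Si](C(C)C)(C(C)C)C(C)C)c(OC)c2)cc1OC | intermediate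
13 | tert-butyl{[(1R,2S)-1-(3,4-dimethoxyphenyl)-3-({3,5-dimethoxy-4-[(triisopropylsilyl)oxy]phenyl}methyl)-2-methylbut-3-en-1-yl]oxy}dimethylsilane | COc1ccc([C@H](O[Si](C)(C)C(C)(C)C)[C@@H](C)C(=C)Cc2cc(OC)c(O[Si](C(C)C)(C(C)C)C(C)C)c(OC)c2)cc1OC | intermediate
14 | 4-[(3S,4R)-4-(3,4-dimethoxyphenyl)-4-hydroxy-3-methyl-2-methylidenebutyl]-2,6-dimethoxyphenol | COc1ccc([C@H](O)[C@@H](C)C(=C)Cc2cc(OC)c(O)c(OC)c2)cc1OC | intermediate
15 | 4-[(2R,3S,4R)-4-(3,4-dimethoxyphenyl)-4-hydroxy-2,3-dimethylbutyl]-2,6-dimethoxyphenol, equally (1R,2S,3R)-1-(3,4-dimethoxyphenyl)-4-(4-hydroxy-3,5-dimethoxyphenyl)-2,3-dimethylbutan-1-ol | COc1ccc([C@H](O)[C@@H](C)[C@H](C)Cc2cc(OC)c(O)c(OC)c2)cc1OC | intermediate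
16 | 4-[(2R,3S,4R)-4-(3,4-dimethoxyphenyl)-4-hydroxy-2,3-dimethylbutylidene]-2,6-dimethoxycyclohexa-2,5-dien-1-one (p-quinone methide, not isolated) | COc1ccc([C@H](O)[C@@H](C)[C@H](C)C=C2C=C(OC)C(=O)C(OC)=C2)cc1OC | intermediate
17 | (2R,3S,4S,5S)-2-(3,4-dimethoxyphenyl)-5-(4-hydroxy-3,5-dimethoxyphenyl)-3,4-dimethyloxolane (2,3-cis, 3,4-trans, 4,5-trans) | COc1ccc([C@@H]2O[C@H](c3cc(OC)c(O)c(OC)c3)[C@@H](C)[C@@H]2C)cc1OC | target

**Step count**

Total: 11 steps. Longest linear sequence: 8 steps (steps 4 to 11 from 5 and 6; equally steps 1 to 3 and 7 to 11 from 1).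

**Steps most likely to fail**

Step 11 (proposed new method). The enzyme may not turn over because the branched diaryl substrate does not fit the active site. The bound quinone methide may tautomerise to the conjugated alkene or be captured by water. The product may be oxidised further at C5, which is again para to the phenol. The fallback uses known chemistry and sets out from 15. Stoichiometric Ag2O in CH2Cl2 at rt should oxidise the 2,6-dimethoxy-4-alkylphenol to the same quinone methide 16. After the silver is filtered off, a catalytic amount of camphorsulfonic acid at 0 °C should complete the 5-exo closure and equilibrate C5 to the trans arrangement through reversible quinone methide formation. The acid treatment is kept brief so that the C2 benzylic ether does not ionise. The sequence comes back to the route at 17 and makes no compound outside the list (F0).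

Step 10. The 1,1-disubstituted double bond may migrate into conjugation with the arene through a rhodium hydride before hydrogen is delivered, facial selectivity may be insufficient, or the free phenol may inhibit the catalyst. The fallback sets out from 13 and relies on substrate-controlled hydroboration instead of chelation. 9-Borabicyclo[3.3.1]nonane in THF should add with the allylic C–H eclipsing the alkene and boron entering anti to the bulky silyloxybenzyl substituent, giving the alkylborane F1 with the same configuration at the future C4. Oxidation with NaBO3·4H2O gives the primary alcohol F2. TsCl in pyridine gives the tosylate F3. LiBHEt3 in THF reduces the tosylate, so the former CH2OH carbon becomes the C4 methyl in the saturated bis-silyl ether F4. Bu4NF then removes both silyl groups and the sequence comes back to the route at 15.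

Step 8. The ketone may enolise toward the doubly activated benzylic CH2, epimerise at the α-centre or convert poorly because of hindrance, and the new alkene may migrate under Lewis acid. The fallback sets out from 10 and avoids the benzyl ketone altogether, so it also replaces step 7. MeMgBr in THF at 0 °C gives the methyl ketone F5. Kinetic deprotonation at the methyl group with KN(SiMe3)2 and trapping with PhNTf2 at −78 °C gives the enol triflate F6. Negishi coupling of F6 with the benzylic zinc chloride F7 (from 4, Zn dust and LiCl in THF) under Pd(PPh3)4 catalysis comes back to the route at 13.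

**Further compounds**

F0 | step 11 | none | none
F1 | step 10 | 9-[(2R,3S,4R)-4-[(tert-butyldimethylsilyl)oxy]-4-(3,4-dimethoxyphenyl)-2-{3,5-dimethoxy-4-[(triisopropylsilyl)oxy]benzyl}-3-methylbutyl]-9-borabicyclo[3.3.1]nonane | COc1ccc([C@H](O[Si](C)(C)C(C)(C)C)[C@@H](C)[C@H](CB3C4CCCC3CCC4)Cc2cc(OC)c(O[Si](C(C)C)(C(C)C)C(C)C)c(OC)c2)cc1OC
F2 | step 10 | (2R,3S,4R)-4-[(tert-butyldimethylsilyl)oxy]-4-(3,4-dimethoxyphenyl)-2-{3,5-dimethoxy-4-[(triisopropylsilyl)oxy]benzyl}-3-methylbutan-1-ol | COc1ccc([C@H](O[Si](C)(C)C(C)(C)C)[C@@H](C)[C@H](CO)Cc2cc(OC)c(O[Si](C(C)C)(C(C)C)C(C)C)c(OC)c2)cc1OC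
F3 | step 10 | (2R,3S,4R)-4-[(tert-butyldimethylsilyl)oxy]-4-(3,4-dimethoxyphenyl)-2-{3,5-dimethoxy-4-[(triisopropylsilyl)oxy]benzyl}-3-methylbutyl 4-methylbenzenesulfonate | COc1ccc([C@H](O[Si](C)(C)C(C)(C)C)[C@@H](C)[C@H](COS(=O)(=O)c3ccc(C)cc3)Cc2cc(OC)c(O[Si](C(C)C)(C(C)C)C(C)C)c(OC)c2)cc1OC
F4 | step 10 | tert-butyl{[(1R,2S,3R)-1-(3,4-dimethoxyphenyl)-4-{3,5-dimethoxy-4-[(triisopropylsilyl)oxy]phenyl}-2,3-dimethylbutyl]oxy}dimethylsilane | COc1ccc([C@H](O[Si](C)(C)C(C)(C)C)[C@@H](C)[C@H](C)Cc2cc(OC)c(O[Si](C(C)C)(C(C)C)C(C)C)c(OC)c2)cc1OC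
F5 | step 8 | (3R,4R)-4-[(tert-butyldimethylsilyl)oxy]-4-(3,4-dimethoxyphenyl)-3-methylbutan-2-one | COc1ccc([C@H](O[Si](C)(C)C(C)(C)C)[C@@H](C)C(C)=O)cc1OC
F6 | step 8 | (3R,4R)-4-[(tert-butyldimethylsilyl)oxy]-4-(3,4-dimethoxyphenyl)-3-methylbut-1-en-2-yl trifluoromethanesulfonate | COc1ccc([C@H](O[Si](C)(C)C(C)(C)C)[C@@H](C)C(=C)OS(=O)(=O)C(F)(F)F)cc1OC
F7 | step 8 | {3,5-dimethoxy-4-[(triisopropylsilyl)oxy]benzyl}zinc chloride | COc1cc(C[Zn]Cl)cc(OC)c1O[Si](C(C)C)(C(C)C)C(C)C
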